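**Retrosynthetic overview**
- The strategy rests on the benzo ring: C4 and C6 are both meta to the ring nitrogen N1 (attached at C7a) and so cannot be brominated directly, but both are ortho to C5. An amino group placed at C5 directs bromine to exactly these two carbons and is then removed.
- C2–Br is disconnected to the lactam C2=O of 4,6-dibromoindolin-2-one (deoxybromination with POBr3).
- C5–H is disconnected to C5–NH2 (diazotisation, then reduction); C4–Br and C6–Br are disconnected to 5-aminoindolin-2-one and two equivalents of NBS.
- 5-Aminoindolin-2-one comes from commercial 5-nitroindolin-2-one by hydrogenation.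
- No ring is formed: both rings are bought as the oxindole, and the five-membered ring is only aromatised in the last step.

Key step: step 2

Remark: the target is planar and has no stereocentre, so it is achiral and the "single enantiomer" is simply the compound itself. No stereocontrol is needed anywhere.

**Route**

Step 1
Reactants: 1 5-nitroindolin-2-one
Product: 2 5-aminoindolin-2-one
Conditions: H2 (1 atm), 10% Pd/C, MeOH–THF, rt; filtered under N2 and used at once
Reagents that add atoms: none
Why: Catalytic hydrogenation of an aromatic nitro group to the aniline; the lactam and the benzylic C3 methylene are inert under these conditions, and the air-sensitive amino anilide is carried on without storage.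

Step 2
Reactants: 2 5-aminoindolin-2-one; 3 N-bromosuccinimide (2.05 equiv)
Product: 5 5-amino-4,6-dibromoindolin-2-one, via 5-amino-6-bromoindolin-2-one 4 (not isolated)
Conditions: NBS (2.05 equiv, in portions), DMF, −10 → 0 °C, dark; then H2O
Reagents that add atoms: N-bromosuccinimide, O=C1CCC(=O)N1Br
Why: Each bromination is an electrophilic aromatic substitution in which Br+ from NBS attacks a carbon ortho to the C5 amino group and the Wheland intermediate is stabilised as an iminium ion by the nitrogen lone pair; the less hindered C6 should react first (monobromide 4) and C4 second. The closest known reaction is the ortho,ortho-dibromination of para-substituted anilines such as 4-aminoacetanilide with two equivalents of NBS or bromine. No ring is closed and no stereocentre is formed, so only site selectivity matters: C4 and C6 against C7, the C3 methylene and the nitrogen atoms. The free amine is by far the strongest donor on the ring, whereas the lactam nitrogen activates only C7 and the already substituted C5, and C7 is meta to the amine. The C3 methylene can brominate only through the lactam enol, which should form slowly in neutral DMF at −10 to 0 °C, and after two brominations the aniline is deactivated and flanked on both sides, so 2.05 equiv of NBS should be consumed at C6 and C4 before anything else reacts.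

Step 3
Reactants: 5 5-amino-4,6-dibromoindolin-2-one
Product: 7 4,6-dibromoindolin-2-one, via arenediazonium hydrogensulfate 6 (not isolated)
Conditions: NaNO2 (1.05 equiv) in conc. H2SO4, added to 5 in AcOH, 0–5 °C; then 50% aq. H3PO2 (excess), 0 °C → rt
Reagents that add atoms: none
Why: Diazotisation followed by hydrodediazoniation with hypophosphorous acid (reductive deamination by a radical chain, the new C5–H coming from a P–H bond); preformed nitrosylsulfuric acid is the standard way to diazotise a weakly basic di-ortho-bromoaniline, one equivalent of it in cold strong acid should react at the amine nitrogen well before the non-enolised C3 methylene, and the aryl bromides and the lactam are inert.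

Step 4
Reactants: 7 4,6-dibromoindolin-2-one; 8 phosphorus oxybromide
Product: 10 2,4,6-tribromo-1H-indole, via indol-2-yl phosphorodibromidate 9 (not isolated)
Conditions: POBr3 (1.5 equiv), imidazole (1.2 equiv), ClCH2CH2Cl, 80 °C; then ice, aq. NaHCO3
Reagents that add atoms: phosphorus oxybromide, O=P(Br)(Br)Br
Why: Deoxybromination of a lactam by Vilsmeier-type activation: the lactam oxygen is phosphorylated, bromide adds to C2 and expels dibromophosphate, and tautomerisation gives the aromatic 2-bromoindole, the established way from oxindoles to 2-bromoindoles; imidazole buffers the HBr, and the two ring bromines should make the product less acid-sensitive than 2-bromoindole itself.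

**Compound list**
1 | 5-nitroindolin-2-one | O=C1Cc2cc([N+](=O)[O-])ccc2N1 | starting material
2 | 5-aminoindolin-2-one | Nc1ccc2NC(=O)Cc2c1 | intermediate
3 | N-bromosuccinimide | O=C1CCC(=O)N1Br | starting material
4 | 5-amino-6-bromoindolin-2-one | Nc1cc2CC(=O)Nc2cc1Br | intermediate
5 | 5-amino-4,6-dibromoindolin-2-one | Nc1c(Br)cc2NC(=O)Cc2c1Br | intermediate
6 | 4,6-dibromo-2-oxoindoline-5-diazonium hydrogensulfate | N#[N+]c1c(Br)cc2NC(=O)Cc2c1Br.OS(=O)(=O)[O-] | intermediate
7 | 4,6-dibromoindolin-2-one | O=C1Cc2c(Br)cc(Br)cc2N1 | intermediate
8 | phosphorus oxybromide | O=P(Br)(Br)Br | starting material
9 | 4,6-dibromo-1H-indol-2-yl phosphorodibromidate | O=P(Br)(Br)Oc1cc2c(Br)cc(Br)cc2[nH]1 | intermediate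
10 | 2,4,6-tribromo-1H-indole | Brc1cc(Br)c2cc(Br)[nH]c2c1 | target

Total step count: 4
Longest linear sequence: 4 steps (1 → 2 → 5 → 7 → 10)

**Steps most likely to fail**

1. Step 2. Site control may be lost: bromine may enter the enolisable C3 methylene (or C7) before both positions ortho to the amine are filled, and the electron-rich amino anilide may be oxidised by NBS. The fallback sets out from 2 and gives up the need for selectivity between ring and methylene. Treatment of 2 with an excess of 3 (about 4.2 equiv) in AcOH at rt to 40 °C should brominate C4, C6 and both C3 hydrogens and give 5-amino-3,3,4,6-tetrabromoindolin-2-one F1. Zinc dust in AcOH at rt then removes only the two bromines alpha to the lactam carbonyl (reductive debromination through the zinc enolate, as used to make oxindoles from 3,3-dibromooxindoles) and leaves the aryl bromides. The fallback comes back to the route at 5.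

2. Step 4. The electron-poor lactam may be activated only slowly, and the 2-bromoindole may decompose or condense with activated lactam in the acidic medium as it forms. The fallback sets out from 7 and installs the C2 bromine by C–H functionalisation instead of through the lactam oxygen. DIBAL-H (toluene–THF, 0 °C → rt, aqueous work-up) reduces the lactam to the hemiaminal, which dehydrates to 4,6-dibromo-1H-indole F2. Iridium-catalysed C–H borylation (B2pin2, cat. [Ir(OMe)(cod)]2/dtbpy, THF, 60 °C) should then give 4,6-dibromo-2-(4,4,5,5-tetramethyl-1,3,2-dioxaborolan-2-yl)-1H-indole F3. C2 is the usual site for N–H indoles, and here C3 is shielded by the peri bromine at C4, C5 lies between two bromines and C7 is ortho to the C6 bromine; aryl bromides are tolerated. Bromodeboronation with CuBr2 (3 equiv, MeOH–H2O, 80 °C) returns to the route at 10.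

3. Step 3. Nitrous acid may nitrosate the C3 methylene in competition with the hindered, weakly basic amine, and the diazonium ion may couple with the enolisable lactam before it is reduced. The fallback sets out from 5 and separates diazotisation from reduction under anhydrous conditions. NOBF4 (1.1 equiv) in MeCN at −30 °C, followed by precipitation with Et2O, should give 4,6-dibromo-2-oxoindoline-5-diazonium tetrafluoroborate F4 as an isolated salt that has never met nitrous acid and is washed free of nitrosating agent. The salt is then reduced in a separate flask with 50% aq. H3PO2 and catalytic Cu2O at 0 °C → rt. The fallback comes back to the route at 7.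

**Further compounds**
F1 | step 2 | 5-amino-3,3,4,6-tetrabromoindolin-2-one | Nc1c(Br)cc2NC(=O)C(Br)(Br)c2c1Br
F2 | step 4 | 4,6-dibromo-1H-indole | Brc1cc(Br)c2cc[nH]c2c1
F3 | step 4 | 4,6-dibromo-2-(4,4,5,5-tetramethyl-1,3,2-dioxaborolan-2-yl)-1H-indole | CC1(C)OB(OC1(C)C)c1cc2c(Br)cc(Br)cc2[nH]1
F4 | step 3 | 4,6-dibromo-2-oxoindoline-5-diazonium tetrafluoroborate | N#[N+]c1c(Br)cc2NC(=O)Cc2c1Br.F[B-](F)(F)F
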